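## Retrosynthetic overview
Label the rings A–E along the chain A–O–B–O–C–O–D–O–E. No ring is constructed; all five arenes come from commercial polyphenols as benzyl ethers, and the four C–O–C bonds are made by Cu-catalysed Ullmann O-arylation.
1. Final step: global hydrogenolysis of 13 O-benzyl groups.
2. Last ether bond: C–O–D, joining fragment A–O–B–O–C(Br) to fragment HO–D–O–E.
3. Fragment A–O–B–O–C(Br): A-iodide plus salicylaldehyde B, then Dakin oxidation to the B phenol, then iodide-selective coupling with the C bromo-iodide.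
4. Fragment HO–D–O–E: E-phenol plus the D bromo-aldehyde, then Dakin oxidation.
5. Order of joining: A–B, then (AB)–C, in parallel E–D, then (ABC)–(DE).

Assumptions:
- The target is achiral, so the "single enantiomer" requirement is moot.
- Benzyl is the global protecting group.
- Phloroglucinol, 2,4,6-trihydroxybenzaldehyde, 3-bromocatechol and 3,4,5-trihydroxybenzaldehyde are commercial.
- Only substrates are numbered; reagents such as BnBr, NIS, NBS and mCPBA are given by SMILES in the "Reagents that add atoms" line.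

## Route

**Step 1**
Reactants: 1, phloroglucinol
Product: 2, 1,3,5-tris(benzyloxy)benzene
Conditions: BnBr (3.3 equiv), K2CO3, DMF, 60 °C
Reagents that add atoms: benzyl bromide, BrCc1ccccc1
Why: Williamson O-benzylation of the three equivalent phenols; no stereocentre is formed.

**Step 2**
Reactants: 2
Product: 3, 2-iodo-1,3,5-tris(benzyloxy)benzene
Conditions: NIS (1.05 equiv), MeCN, 0 °C → rt
Reagents that add atoms: N-iodosuccinimide, O=C1CCC(=O)N1I
Why: Electrophilic aromatic iodination of the symmetric, highly electron-rich ring gives a single regioisomer (all ring CH positions are equivalent); no stereocentre.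

**Step 3**
Reactants: 4, 2,4,6-trihydroxybenzaldehyde
Product: 5, 4,6-bis(benzyloxy)-2-hydroxybenzaldehyde
Conditions: BnBr (2.1 equiv), K2CO3, acetone, reflux
Reagents that add atoms: benzyl bromide, BrCc1ccccc1
Why: Selective Williamson bis-O-benzylation; the remaining ortho-OH is hydrogen-bonded to the CHO and so is the least reactive (assumed regiochemistry); no stereocentre.

**Step 4**
Reactants: 3, aryl iodide; 5, salicylaldehyde (iodide 1.5 equiv)
Product: 6, 4,6-bis(benzyloxy)-2-[2,4,6-tris(benzyloxy)phenoxy]benzaldehyde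
Conditions: CuI (20 mol%), picolinic acid (40 mol%), K3PO4, DMSO, 90 °C
Reagents that add atoms: none
Why: Ligand-accelerated Ullmann-type C–O coupling, aided by the chelating ortho-alkoxy and ortho-CHO groups, forms the A–O–B bond; no stereocentre.

**Step 5**
Reactants: 6
Product: 7, 2,4-bis(benzyloxy)-6-[2,4,6-tris(benzyloxy)phenoxy]phenol
Conditions: (i) mCPBA, CH2Cl2, 0 °C → rt; (ii) K2CO3, MeOH, rt
Reagents that add atoms: mCPBA, OOC(=O)c1cccc(Cl)c1 (supplies the phenol oxygen)
Why: Dakin-type Baeyer–Villiger oxidation of the very electron-rich 2,4,6-trialkoxybenzaldehyde gives the aryl formate, which methanolysis converts to the hindered phenol at b6; no stereocentre.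

**Step 6**
Reactants: 8, 3-bromocatechol
Product: 9, 1,2-bis(benzyloxy)-3-bromobenzene
Conditions: BnBr (2.2 equiv), K2CO3, DMF, rt
Reagents that add atoms: benzyl bromide, BrCc1ccccc1
Why: Williamson bis-O-benzylation; no stereocentre.

**Step 7**
Reactants: 9
Product: 10, 1,2-bis(benzyloxy)-3-bromo-5-iodobenzene
Conditions: NIS (1.05 equiv), cat. TFA, MeCN, rt
Reagents that add atoms: N-iodosuccinimide, O=C1CCC(=O)N1I
Why: Electrophilic iodination occurs para to an OBn group and away from the Br, giving a differentiated I/Br ring C (assumed regiochemistry); no stereocentre.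

**Step 8**
Reactants: 7, phenol; 10, dihalide (2.5 equiv)
Product: 11, 3-bromo-4,5-bis(benzyloxy)phenyl 2,4-bis(benzyloxy)-6-[2,4,6-tris(benzyloxy)phenoxy]phenyl ether
Conditions: CuI (20 mol%), picolinic acid (40 mol%), K3PO4, DMSO, 70 °C
Reagents that add atoms: none
Why: Ullmann coupling at 70 °C reacts only the unhindered C–I bond; the C–Br bond, which is ortho to OBn, survives, and excess 10 suppresses double arylation; no stereocentre.

**Step 9**
Reactants: 12, 3,4,5-trihydroxybenzaldehyde
Product: 13, 3,4,5-tris(benzyloxy)benzaldehyde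
Conditions: BnBr (3.3 equiv), K2CO3, DMF, 60 °C
Reagents that add atoms: benzyl bromide, BrCc1ccccc1
Why: Williamson tri-O-benzylation; no stereocentre.

**Step 10**
Reactants: 13
Product: 14, 2-bromo-3,4,5-tris(benzyloxy)benzaldehyde
Conditions: NBS (1.1 equiv), DMF, 50 °C
Reagents that add atoms: N-bromosuccinimide, O=C1CCC(=O)N1Br
Why: Electrophilic bromination of the C2-symmetric ring has only one possible product, bromination ortho to CHO and ortho/para to OBn; no stereocentre.

**Step 11**
Reactants: 13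
Product: 15, 3,4,5-tris(benzyloxy)phenol
Conditions: (i) mCPBA, CH2Cl2, 0 °C → rt; (ii) K2CO3, MeOH, rt
Reagents that add atoms: mCPBA, OOC(=O)c1cccc(Cl)c1
Why: Dakin-type Baeyer–Villiger oxidation followed by formate methanolysis converts CHO to OH; no stereocentre.

**Step 12**
Reactants: 14, ortho-bromo aldehyde; 15, phenol (1.5 equiv)
Product: 16, 3,4,5-tris(benzyloxy)-2-[3,4,5-tris(benzyloxy)phenoxy]benzaldehyde
Conditions: CuI (20 mol%), picolinic acid (40 mol%), K3PO4, DMSO, 100 °C
Reagents that add atoms: none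
Why: Ullmann-type coupling of an unhindered phenol with an aryl bromide activated and directed by the ortho-CHO forms the D–O–E bond; no stereocentre.

**Step 13**
Reactants: 16
Product: 17, 3,4,5-tris(benzyloxy)-2-[3,4,5-tris(benzyloxy)phenoxy]phenol
Conditions: (i) mCPBA, CH2Cl2, 0 °C → rt; (ii) K2CO3, MeOH, rt
Reagents that add atoms: mCPBA, OOC(=O)c1cccc(Cl)c1
Why: Dakin-type oxidation of the alkoxy-rich aldehyde unmasks the D1 phenol without touching the benzyl ethers or the new diaryl ether; no stereocentre.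

**Step 14**
Reactants: 11, aryl bromide; 17, phenol (1.5 equiv)
Product: 18, per-O-benzyl pentaaryl ether (13 OBn)
Conditions: CuI (30 mol%), picolinic acid (60 mol%), K3PO4, DMSO, 100 °C
Reagents that add atoms: none
Why: Convergent Ullmann-type C–O coupling forms the C5–O–D1 bond; the ortho-OBn group on the bromide assists Cu insertion; no stereocentre.

**Step 15**
Reactants: 18
Product: 19, Pseudopentafuhalol D
Conditions: H2 (1 atm), Pd(OH)2/C, THF/MeOH 1:1, rt
Reagents that add atoms: none (H2 adds only hydrogen)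
Why: Catalytic hydrogenolysis cleaves all 13 benzyl ethers to the free phenols while the diaryl ether C–O bonds and aromatic rings remain intact; the target has no stereocentres.

## Compound list
1 | phloroglucinol | Oc1cc(O)cc(O)c1 | starting material
2 | 1,3,5-tris(benzyloxy)benzene | c1ccc(COc2cc(OCc3ccccc3)cc(OCc3ccccc3)c2)cc1 | intermediate
3 | 2-iodo-1,3,5-tris(benzyloxy)benzene | Ic1c(OCc2ccccc2)cc(OCc2ccccc2)cc1OCc1ccccc1 | intermediate
4 | 2,4,6-trihydroxybenzaldehyde | O=Cc1c(O)cc(O)cc1O | starting material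
5 | 4,6-bis(benzyloxy)-2-hydroxybenzaldehyde | O=Cc1c(O)cc(OCc2ccccc2)cc1OCc1ccccc1 | intermediate
6 | 4,6-bis(benzyloxy)-2-[2,4,6-tris(benzyloxy)phenoxy]benzaldehyde | O=Cc1c(OCc2ccccc2)cc(OCc2ccccc2)cc1Oc1c(OCc2ccccc2)cc(OCc2ccccc2)cc1OCc1ccccc1 | intermediate
7 | 2,4-bis(benzyloxy)-6-[2,4,6-tris(benzyloxy)phenoxy]phenol | Oc1c(OCc2ccccc2)cc(OCc2ccccc2)cc1Oc1c(OCc2ccccc2)cc(OCc2ccccc2)cc1OCc1ccccc1 | intermediate
8 | 3-bromocatechol | Oc1cccc(Br)c1O | starting material
9 | 1,2-bis(benzyloxy)-3-bromobenzene | Brc1cccc(OCc2ccccc2)c1OCc1ccccc1 | intermediate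
10 | 1,2-bis(benzyloxy)-3-bromo-5-iodobenzene | Brc1cc(I)cc(OCc2ccccc2)c1OCc1ccccc1 | intermediate
11 | 3-bromo-4,5-bis(benzyloxy)phenyl 2,4-bis(benzyloxy)-6-[2,4,6-tris(benzyloxy)phenoxy]phenyl ether | Brc1cc(Oc2c(OCc3ccccc3)cc(OCc3ccccc3)cc2Oc2c(OCc3ccccc3)cc(OCc3ccccc3)cc2OCc2ccccc2)cc(OCc2ccccc2)c1OCc1ccccc1 | intermediate
12 | 3,4,5-trihydroxybenzaldehyde | O=Cc1cc(O)c(O)c(O)c1 | starting material
13 | 3,4,5-tris(benzyloxy)benzaldehyde | O=Cc1cc(OCc2ccccc2)c(OCc2ccccc2)c(OCc2ccccc2)c1 | intermediate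
14 | 2-bromo-3,4,5-tris(benzyloxy)benzaldehyde | O=Cc1cc(OCc2ccccc2)c(OCc2ccccc2)c(OCc2ccccc2)c1Br | intermediate
15 | 3,4,5-tris(benzyloxy)phenol | Oc1cc(OCc2ccccc2)c(OCc2ccccc2)c(OCc2ccccc2)c1 | intermediate
16 | 3,4,5-tris(benzyloxy)-2-[3,4,5-tris(benzyloxy)phenoxy]benzaldehyde | O=Cc1cc(OCc2ccccc2)c(OCc2ccccc2)c(OCc2ccccc2)c1Oc1cc(OCc2ccccc2)c(OCc2ccccc2)c(OCc2ccccc2)c1 | intermediate
17 | 3,4,5-tris(benzyloxy)-2-[3,4,5-tris(benzyloxy)phenoxy]phenol | Oc1cc(OCc2ccccc2)c(OCc2ccccc2)c(OCc2ccccc2)c1Oc1cc(OCc2ccccc2)c(OCc2ccccc2)c(OCc2ccccc2)c1 | intermediate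
18 | per-O-benzyl Pseudopentafuhalol D (13 OBn) | c%10ccccc%10COc1cc(OCc%10ccccc%10)c(Oc2cc(OCc%10ccccc%10)cc(OCc%10ccccc%10)c2Oc2cc(OCc%10ccccc%10)c(OCc%10ccccc%10)c(Oc3cc(OCc%10ccccc%10)c(OCc%10ccccc%10)c(OCc%10ccccc%10)c3Oc3cc(OCc%10ccccc%10)c(OCc%10ccccc%10)c(OCc%10ccccc%10)c3)c2)c(OCc%10ccccc%10)c1 | intermediate
19 | Pseudopentafuhalol D (C30H22O17, achiral) | Oc1cc(O)c(Oc2cc(O)cc(O)c2Oc2cc(O)c(O)c(Oc3cc(O)c(O)c(O)c3Oc3cc(O)c(O)c(O)c3)c2)c(O)c1 | target

## Totals
- Total steps: 15.
- Longest linear sequence: 7 steps (1 → 2 → 3 → 6 → 7 → 11 → 18 → 19, i.e. steps 1, 2, 4, 5, 8, 14, 15).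

## Three steps most likely to fail
1. **Step 4 (A–O–B bond).** The aryl iodide has two ortho-OBn groups, and the phenol is chelated to the CHO and electron-rich, so the coupling may be slow.
   Fallback: form this bond by metal-free O-arylation of phenol 5 with a [2,4,6-tris(benzyloxy)phenyl](aryl)iodonium salt instead of Cu catalysis.
2. **Step 10 (ring bromination of the CHO-deactivated ring).** It may be sluggish or cause benzyl ether or benzylic side reactions.
   Fallback: make 14 by directed ortho-metalation of 13 as its in-situ α-amino-alkoxide (LiN-methylpiperazide, s-BuLi), then quench with a Br+ source (C2Br2Cl4).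
3. **Step 14 (joining the two large fragments).** The coupling is between a hindered bromide and a hindered phenol at high molecular weight.
   Fallback: convert bromide 11 to its boronic ester by Miyaura borylation, then join it to phenol 17 by Chan–Lam Cu(II) coupling at rt, which is a different bond-forming mechanism.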